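**Retrosynthetic overview**

1. The strategy rests on the acyl ring: its quaternary C1 (bearing OH and the ester carbonyl) lies between the alkene carbon C2 (of C2=C3) and the ketone carbon C6. This α-hydroxy β-keto ester is the ketol isomer of a 2-(1-hydroxycyclopent-2-en-1-yl)-2-oxoacetate, so C1–C2 is disconnected by a retro-1,2-shift that contracts the cyclohexenone to a cyclopentene carbinol.
2. The keto ester comes from the diazoacetate on the terminal C3 oxygen of the silylated trimer, by aldol-type addition to cyclopent-2-en-1-one, separation of the carbinol epimers and oxidation of the diazo carbon.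
3. The trimer epicatechin-(4β→8)-catechin-(4α→8)-catechin comes from two Lewis-acid C4→C8 flavan couplings in the benzyl ether series (middle–terminal first, then upper–middle). The C3 oxygens of the upper and middle units are TBS ethers, so only the terminal C3–OH is ever free.
4. The benzyl ethers are exchanged for TBS ethers before any alkene or diazo group is present: hydrogenolysis, then silylation in two stages of six phenols (ring-A phenols while the ring-B catechols are held as phenylboronates, then ring B). One buffered fluoride step at the end frees all fourteen silyl ethers.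
5. Ring order: flavan rings A, B and C come from the pool; interflavan bond M–T, then U–M; the cyclopentene is attached in step 15; the six-membered acyl ring is formed in step 17 by ring expansion.

Key step: step 17

Remark on names: U = upper (−)-epicatechin unit, M = middle (+)-catechin unit, T = terminal (+)-catechin unit; TBS = tert-butyldimethylsilyl; acyl-ring atoms are numbered as in the target (C1 quaternary, C2=C3 alkene, C6 ketone).
Remark on stereocontrol: a lithiated diazoacetate is not expected to distinguish the two faces of cyclopent-2-en-1-one, and the flavan stereocentres are too remote to do so; the (1R) carbinol is therefore secured in step 15 by separation of the two epimers, not by induction.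
Remark on protecting groups: the C3 oxygens of U and M are silylated throughout, so that no free secondary carbinol meets the amide base or the Lewis acid and only the T C3–OH can be acylated.

**Route**

Step 1
Reactants: 1 (+)-catechin
Product: 2 5,7,3',4'-tetra-O-benzyl-(+)-catechin
Conditions: BnBr (4.4 equiv), K2CO3, DMF, 0 °C → rt
Reagents that add atoms: benzyl bromide, BrCc1ccccc1
Why: Williamson etherification of the four phenols, which K2CO3 deprotonates while the secondary C3–OH stays free; no stereocentre is touched.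

Step 2
Reactants: 2 5,7,3',4'-tetra-O-benzyl-(+)-catechin
Product: 3 5,7,3',4'-tetra-O-benzyl-3-O-TBS-(+)-catechin
Conditions: TBSOTf, 2,6-lutidine, CH2Cl2, 0 °C
Reagents that add atoms: tert-butyldimethylsilyl trifluoromethanesulfonate, CC(C)(C)[Si](C)(C)OS(=O)(=O)C(F)(F)F
Why: Silyl ether formation at the one remaining hydroxyl with the reactive silyl triflate; the C–O bond is not broken, so C3 keeps its configuration.

Step 3
Reactants: 3 5,7,3',4'-tetra-O-benzyl-3-O-TBS-(+)-catechin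
Product: 4 5,7,3',4'-tetra-O-benzyl-3-O-TBS-4β-(2-ethoxyethoxy)-(+)-catechin
Conditions: DDQ (2 equiv), 2-ethoxyethanol (5 equiv), CH2Cl2, rt
Reagents that add atoms: 2-ethoxyethanol, CCOCCO
Why: Oxidative benzylic C–H alkoxylation, in which DDQ abstracts hydride from C4 (cation stabilised by the 5,7-dialkoxy ring A) and the alcohol is expected to add anti to the C2 aryl group (4β, as drawn); the C4 configuration is immaterial because C4 is ionised again in step 7.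

Step 4
Reactants: 5 (−)-epicatechin
Product: 6 5,7,3',4'-tetra-O-benzyl-(−)-epicatechin
Conditions: BnBr (4.4 equiv), K2CO3, DMF, 0 °C → rt
Reagents that add atoms: benzyl bromide, BrCc1ccccc1
Why: Williamson etherification of the four phenols as in step 1; no stereocentre is touched.

Step 5
Reactants: 6 5,7,3',4'-tetra-O-benzyl-(−)-epicatechin
Product: 7 5,7,3',4'-tetra-O-benzyl-3-O-TBS-(−)-epicatechin
Conditions: TBSOTf, 2,6-lutidine, CH2Cl2, 0 °C
Reagents that add atoms: tert-butyldimethylsilyl trifluoromethanesulfonate, CC(C)(C)[Si](C)(C)OS(=O)(=O)C(F)(F)F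
Why: Silyl ether formation at the axial C3–OH, for which the silyl triflate is reactive enough; C3 keeps its configuration.

Step 6
Reactants: 7 5,7,3',4'-tetra-O-benzyl-3-O-TBS-(−)-epicatechin
Product: 8 5,7,3',4'-tetra-O-benzyl-3-O-TBS-4β-(2-ethoxyethoxy)-(−)-epicatechin
Conditions: DDQ (2 equiv), 2-ethoxyethanol (5 equiv), CH2Cl2, rt
Reagents that add atoms: 2-ethoxyethanol, CCOCCO
Why: Oxidative benzylic C–H alkoxylation at C4 as in step 3, with the alcohol adding anti to the C2 aryl and C3 silyloxy groups (4β); the C4 configuration is lost again on ionisation in step 8.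

Step 7
Reactants: 4 5,7,3',4'-tetra-O-benzyl-3-O-TBS-4β-(2-ethoxyethoxy)-(+)-catechin; 2 5,7,3',4'-tetra-O-benzyl-(+)-catechin (4 equiv, excess recovered)
Product: 9 M–T dimer [5,7,3',4'-tetra-O-benzyl-3-O-TBS-catechin]-(4α→8)-[5,7,3',4'-tetra-O-benzylcatechin]
Conditions: TMSOTf (0.2 equiv), CH2Cl2, −78 °C; then Et3N
Reagents that add atoms: none
Why: Lewis-acid ionisation of the C4 ether gives the benzylic flavan-4-yl cation, which alkylates the most nucleophilic ring-A position C8 of excess 2 (Friedel–Crafts-type flavan coupling); the bulky 3-O-TBS group on the β face should direct attack to the α face and so set the 4α (3,4-trans) centre, and the excess of 2 suppresses self-condensation.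

Step 8
Reactants: 8 5,7,3',4'-tetra-O-benzyl-3-O-TBS-4β-(2-ethoxyethoxy)-(−)-epicatechin; 9 M–T dimer (2 equiv, excess recovered)
Product: 10 U–M–T trimer [5,7,3',4'-tetra-O-benzyl-3-O-TBS-epicatechin]-(4β→8)-[5,7,3',4'-tetra-O-benzyl-3-O-TBS-catechin]-(4α→8)-[5,7,3',4'-tetra-O-benzylcatechin]
Conditions: TMSOTf (0.2 equiv), CH2Cl2, −78 → −40 °C, slow addition of 8; then Et3N
Reagents that add atoms: none
Why: The same Friedel–Crafts-type flavan coupling, in which the epicatechin-derived C4 cation is attacked by the free C8 of unit M, the most reactive and least encumbered ring-A position of 9; approach anti to both the C2 aryl and the C3 silyloxy group sets the 4β centre.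

Step 9
Reactants: 10 U–M–T trimer (twelve benzyl ethers)
Product: 11 [3-O-TBS-epicatechin]-(4β→8)-[3-O-TBS-catechin]-(4α→8)-catechin (twelve free phenols; T C3–OH free)
Conditions: H2 (1 atm), Pd(OH)2/C, THF/EtOAc, rt
Reagents that add atoms: none
Why: Hydrogenolysis of the benzyl aryl ethers in a neutral, non-alcoholic medium leaves the secondary TBS ethers and the C4–C8 bonds intact; it is placed here because no alkene or diazo group is present yet.

Step 10
Reactants: 11 dodecaphenol carrying 3-O-TBS groups on U and M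
Product: 12 tris(3',4'-O-phenylboronate) of 11 (each ring-B catechol closed to a 2-phenyl-1,3,2-benzodioxaborole; six ring-A phenols and T C3–OH free)
Conditions: PhB(OH)2 (3.1 equiv), 4 Å MS, THF, rt, argon; evaporation from toluene, used crude
Reagents that add atoms: phenylboronic acid, OB(O)c1ccccc1
Why: Boronic ester formation, in which only a 1,2-diphenol can close the five-membered cyclic boronate, so the three ring-B catechols are masked while the meta-related ring-A phenols and the isolated T C3–OH stay free; this divides the twelve phenols into two sets of six that can each be silylated to completion on a defined intermediate.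

Step 11
Reactants: 12 tris(3',4'-O-phenylboronate) of 11
Product: 14 ring-A hexa-O-TBS ether of 11 (5,7-di-O-TBS on every unit; ring-B catechols free; T C3–OH free), via hexa-O-TBS tris(phenylboronate) 13 (not isolated)
Conditions: TBSCl (9 equiv), iPr2NEt (12 equiv), DMF, rt, argon; then pinacol (6 equiv), THF, rt
Reagents that add atoms: tert-butyldimethylsilyl chloride, CC(C)(C)[Si](C)(C)Cl
Why: Silylation of the six ring-A phenols with the silyl chloride and a hindered amine that does not bind boron, followed by transesterification of the labile catechol boronates to the more stable pinacol boronate, which releases the catechols; a boronate lost early would only expose a phenol that step 12 silylates in any case, and the hindered secondary T C3–OH is not silylated by the chloride.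

Step 12
Reactants: 14 ring-A hexa-O-TBS ether of 11
Product: 15 silylated trimer alcohol [3,5,7,3',4'-penta-O-TBS-epicatechin]-(4β→8)-[3,5,7,3',4'-penta-O-TBS-catechin]-(4α→8)-[5,7,3',4'-tetra-O-TBS-catechin] (T C3–OH free)
Conditions: TBSCl (9 equiv), imidazole (18 equiv), DMF, rt, argon
Reagents that add atoms: tert-butyldimethylsilyl chloride, CC(C)(C)[Si](C)(C)Cl
Why: Silylation of the six exposed ring-B phenols with TBSCl and imidazole, which is much faster at phenols than at the hindered secondary flavan C3–OH, so the T C3–OH should remain the only free hydroxyl; no stereocentre is touched.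

Step 13
Reactants: 15 silylated trimer alcohol
Product: 16 T 3-O-(2-bromoacetate) of 15
Conditions: BrCH2COBr (2 equiv), pyridine, CH2Cl2, −20 → 0 °C
Reagents that add atoms: bromoacetyl bromide, BrCC(Br)=O
Why: Ester formation at the only free hydroxyl with the acid bromide; the C3–O bond is not broken, so the configuration is retained.

Step 14
Reactants: 16 T 3-O-(2-bromoacetate) of 15
Product: 18 T 3-O-(2-diazoacetate) of 15, via N-alkylated ditosylhydrazide 17 (not isolated)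
Conditions: TsNHNHTs (2 equiv), DBU (5 equiv), THF (anhydrous), 0 °C, 15 min
Reagents that add atoms: N,N'-ditosylhydrazine, Cc1ccc(cc1)S(=O)(=O)NNS(=O)(=O)c1ccc(C)cc1
Why: Fukuyama diazoacetate synthesis, in which the hydrazide anion displaces bromide and DBU then expels two sulfinates to leave the diazo group; the short anhydrous treatment should spare the aryl silyl ethers.

Step 15
Reactants: 18 T 3-O-(2-diazoacetate) of 15; 19 cyclopent-2-en-1-one (3 equiv)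
Product: 21 T 3-O-[2-diazo-2-((1R)-1-hydroxycyclopent-2-en-1-yl)acetate] of 15, via lithiated diazoacetate 20 (not isolated)
Conditions: LiN(iPr)2 (1.15 equiv), THF, −78 °C; then 19, −78 °C; AcOH, −78 °C
Reagents that add atoms: none
Why: Aldol-type 1,2-addition of the lithiated diazoacetate to the ketone carbonyl (kinetic at −78 °C, cold quench against retro-aldol); the new carbinol centre is not controlled, so both epimers are expected and the (1R) epimer 21 is isolated by preparative HPLC on silica.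

Step 16
Reactants: 21 T 3-O-[2-diazo-2-((1R)-1-hydroxycyclopent-2-en-1-yl)acetate] of 15
Product: 22 T 3-O-[2-((1R)-1-hydroxycyclopent-2-en-1-yl)-2-oxoacetate] of 15
Conditions: DMDO (1.2 equiv, in acetone), CH2Cl2, −40 → 0 °C
Reagents that add atoms: dimethyldioxirane, CC1(C)OO1
Why: Oxygen-atom transfer from the dioxirane to the nucleophilic diazo carbon with loss of N2 (diazo-to-ketone oxidation) should be much faster than epoxidation of the allylic alkene or attack on the silylated arenes; the carbinol centre is untouched.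

Step 17
Reactants: 22 T 3-O-[2-((1R)-1-hydroxycyclopent-2-en-1-yl)-2-oxoacetate] of 15
Product: 23 T 3-O-[(1S)-1-hydroxy-6-oxocyclohex-2-ene-1-carboxylate] of 15
Conditions: Cu(OTf)2 (20 mol %), 2,6-di-tert-butylpyridine (40 mol %), 4 Å MS, CH2Cl2, 0 °C → rt
Reagents that add atoms: none
Why: Cu(OTf)2 is expected to hold the tertiary hydroxyl oxygen and the neighbouring keto oxygen of 22 in a five-membered chelate, and within it the alkene carbon of the five-membered ring (the future C2) moves with its bonding electrons from the carbinol carbon onto the keto carbon, the carbinol carbon ending as the C6 ketone. The closest known reaction is the Lewis-acid-promoted α-ketol (acyloin) rearrangement of β-hydroxy α-keto esters to α-hydroxy β-keto esters, which is also known in ring-expanding form. The six-membered ring is closed by this one-carbon ring expansion of the cyclopentene (a 1,2-shift, not an end-to-end cyclisation), which forms the C1–C2 bond. The new quaternary centre C1 is controlled by the (R)-carbinol of 22: in the syn-periplanar O–C–C=O chelate the alkene carbon sits over one face of the keto group only and migrates suprafacially, so that (R) becomes (S). The step needs migration of the sp2 carbon rather than the ring CH2, which the higher migratory aptitude of an alkenyl group (π-assistance in the bridged transition state) should secure, and it must stop before a second ketol shift of the ester group to the conjugated enone, for which the low temperature and the catalytic, buffered Lewis acid are chosen. The driving force is the change from a vicinal dicarbonyl to a chelated β-keto ester in an unstrained ring, and the hindered pyridine scavenges TfOH so that the silyl ethers and the interflavan bonds should survive.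

Step 18
Reactants: 23 T 3-O-[(1S)-1-hydroxy-6-oxocyclohex-2-ene-1-carboxylate] of 15
Product: 24 epicatechin-(4β→8)-catechin-(4α→8)-catechin 3-O-[(1S)-1-hydroxy-6-oxocyclohex-2-ene-1-carboxylate] on unit T (CNP0159807.2)
Conditions: HF·pyridine (excess), pyridine, THF, 0 °C → rt, argon; Me3SiOMe quench
Reagents that add atoms: none
Why: Fluoride-mediated Si–O cleavage of the twelve aryl and two secondary alkyl silyl ethers under weakly acidic, buffered conditions, under which the base-labile α-hydroxy β-keto ester and the acid-labile interflavan bonds should both survive; no stereocentre is affected.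

**Compound list**

1 | (+)-catechin | O[C@H]1Cc2c(O)cc(O)cc2O[C@@H]1c1ccc(O)c(O)c1 | starting material
2 | 5,7,3',4'-tetra-O-benzyl-(+)-catechin | O[C@H]1Cc2c(OCc3ccccc3)cc(OCc3ccccc3)cc2O[C@@H]1c1ccc(OCc2ccccc2)c(OCc2ccccc2)c1 | intermediate
3 | 5,7,3',4'-tetra-O-benzyl-3-O-TBS-(+)-catechin | CC(C)(C)[Si](C)(C)O[C@H]1Cc2c(OCc3ccccc3)cc(OCc3ccccc3)cc2O[C@@H]1c1ccc(OCc2ccccc2)c(OCc2ccccc2)c1 | intermediate
4 | 5,7,3',4'-tetra-O-benzyl-3-O-TBS-4β-(2-ethoxyethoxy)-(+)-catechin | CCOCCO[C@H]1c2c(OCc3ccccc3)cc(OCc3ccccc3)cc2O[C@H](c2ccc(OCc3ccccc3)c(OCc3ccccc3)c2)[C@H]1O[Si](C)(C)C(C)(C)C | intermediate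
5 | (−)-epicatechin | O[C@@H]1Cc2c(O)cc(O)cc2O[C@@H]1c1ccc(O)c(O)c1 | starting material
6 | 5,7,3',4'-tetra-O-benzyl-(−)-epicatechin | O[C@@H]1Cc2c(OCc3ccccc3)cc(OCc3ccccc3)cc2O[C@@H]1c1ccc(OCc2ccccc2)c(OCc2ccccc2)c1 | intermediate
7 | 5,7,3',4'-tetra-O-benzyl-3-O-TBS-(−)-epicatechin | CC(C)(C)[Si](C)(C)O[C@@H]1Cc2c(OCc3ccccc3)cc(OCc3ccccc3)cc2O[C@@H]1c1ccc(OCc2ccccc2)c(OCc2ccccc2)c1 | intermediate
8 | 5,7,3',4'-tetra-O-benzyl-3-O-TBS-4β-(2-ethoxyethoxy)-(−)-epicatechin | CCOCCO[C@H]1c2c(OCc3ccccc3)cc(OCc3ccccc3)cc2O[C@H](c2ccc(OCc3ccccc3)c(OCc3ccccc3)c2)[C@@H]1O[Si](C)(C)C(C)(C)C | intermediate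
9 | M–T dimer [5,7,3',4'-tetra-O-benzyl-3-O-TBS-catechin]-(4α→8)-[5,7,3',4'-tetra-O-benzylcatechin] | O[C@H]1Cc2c(OCc5ccccc5)cc(OCc5ccccc5)c([C@@H]3c4c(OCc5ccccc5)cc(OCc5ccccc5)cc4O[C@H](c4ccc(OCc5ccccc5)c(OCc5ccccc5)c4)[C@H]3O[Si](C)(C)C(C)(C)C)c2O[C@@H]1c1ccc(OCc5ccccc5)c(OCc5ccccc5)c1 | intermediate
10 | U–M–T trimer [5,7,3',4'-tetra-O-benzyl-3-O-TBS-epicatechin]-(4β→8)-[5,7,3',4'-tetra-O-benzyl-3-O-TBS-catechin]-(4α→8)-[5,7,3',4'-tetra-O-benzylcatechin] | O[C@H]1Cc2c(OCc7ccccc7)cc(OCc7ccccc7)c([C@@H]3c4c(OCc7ccccc7)cc(OCc7ccccc7)c([C@H]5c6c(OCc7ccccc7)cc(OCc7ccccc7)cc6O[C@H](c6ccc(OCc7ccccc7)c(OCc7ccccc7)c6)[C@@H]5O[Si](C)(C)C(C)(C)C)c4O[C@H](c4ccc(OCc7ccccc7)c(OCc7ccccc7)c4)[C@H]3O[Si](C)(C)C(C)(C)C)c2O[C@@H]1c1ccc(OCc7ccccc7)c(OCc7ccccc7)c1 | intermediate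
11 | [3-O-TBS-epicatechin]-(4β→8)-[3-O-TBS-catechin]-(4α→8)-catechin (twelve free phenols; T C3–OH free) | O[C@H]1Cc2c(O)cc(O)c([C@@H]3c4c(O)cc(O)c([C@H]5c6c(O)cc(O)cc6O[C@H](c6ccc(O)c(O)c6)[C@@H]5O[Si](C)(C)C(C)(C)C)c4O[C@H](c4ccc(O)c(O)c4)[C@H]3O[Si](C)(C)C(C)(C)C)c2O[C@@H]1c1ccc(O)c(O)c1 | intermediate
12 | tris(3',4'-O-phenylboronate) of 11 (ring-B catechols as 2-phenyl-1,3,2-benzodioxaboroles) | O[C@H]1Cc2c(O)cc(O)c([C@@H]3c4c(O)cc(O)c([C@H]5c6c(O)cc(O)cc6O[C@H](c6ccc7OB(c8ccccc8)Oc7c6)[C@@H]5O[Si](C)(C)C(C)(C)C)c4O[C@H](c4ccc5OB(c6ccccc6)Oc5c4)[C@H]3O[Si](C)(C)C(C)(C)C)c2O[C@@H]1c1ccc2OB(c3ccccc3)Oc2c1 | intermediate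
13 | ring-A hexa-O-TBS ether of tris(phenylboronate) 12 | O[C@H]1Cc2c(O[Si](C)(C)C(C)(C)C)cc(O[Si](C)(C)C(C)(C)C)c([C@@H]3c4c(O[Si](C)(C)C(C)(C)C)cc(O[Si](C)(C)C(C)(C)C)c([C@H]5c6c(O[Si](C)(C)C(C)(C)C)cc(O[Si](C)(C)C(C)(C)C)cc6O[C@H](c6ccc7OB(c8ccccc8)Oc7c6)[C@@H]5O[Si](C)(C)C(C)(C)C)c4O[C@H](c4ccc5OB(c6ccccc6)Oc5c4)[C@H]3O[Si](C)(C)C(C)(C)C)c2O[C@@H]1c1ccc2OB(c3ccccc3)Oc2c1 | intermediate
14 | ring-A hexa-O-TBS ether of 11 (5,7-di-O-TBS on every unit; ring-B catechols free; T C3–OH free) | O[C@H]1Cc2c(O[Si](C)(C)C(C)(C)C)cc(O[Si](C)(C)C(C)(C)C)c([C@@H]3c4c(O[Si](C)(C)C(C)(C)C)cc(O[Si](C)(C)C(C)(C)C)c([C@H]5c6c(O[Si](C)(C)C(C)(C)C)cc(O[Si](C)(C)C(C)(C)C)cc6O[C@H](c6ccc(O)c(O)c6)[C@@H]5O[Si](C)(C)C(C)(C)C)c4O[C@H](c4ccc(O)c(O)c4)[C@H]3O[Si](C)(C)C(C)(C)C)c2O[C@@H]1c1ccc(O)c(O)c1 | intermediate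
15 | silylated trimer alcohol [3,5,7,3',4'-penta-O-TBS-epicatechin]-(4β→8)-[3,5,7,3',4'-penta-O-TBS-catechin]-(4α→8)-[5,7,3',4'-tetra-O-TBS-catechin] (T C3–OH free) | O[C@H]1Cc2c(O[Si](C)(C)C(C)(C)C)cc(O[Si](C)(C)C(C)(C)C)c([C@@H]3c4c(O[Si](C)(C)C(C)(C)C)cc(O[Si](C)(C)C(C)(C)C)c([C@H]5c6c(O[Si](C)(C)C(C)(C)C)cc(O[Si](C)(C)C(C)(C)C)cc6O[C@H](c6ccc(O[Si](C)(C)C(C)(C)C)c(O[Si](C)(C)C(C)(C)C)c6)[C@@H]5O[Si](C)(C)C(C)(C)C)c4O[C@H](c4ccc(O[Si](C)(C)C(C)(C)C)c(O[Si](C)(C)C(C)(C)C)c4)[C@H]3O[Si](C)(C)C(C)(C)C)c2O[C@@H]1c1ccc(O[Si](C)(C)C(C)(C)C)c(O[Si](C)(C)C(C)(C)C)c1 | intermediate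
16 | T 3-O-(2-bromoacetate) of 15 | BrCC(=O)O[C@H]1Cc2c(O[Si](C)(C)C(C)(C)C)cc(O[Si](C)(C)C(C)(C)C)c([C@@H]3c4c(O[Si](C)(C)C(C)(C)C)cc(O[Si](C)(C)C(C)(C)C)c([C@H]5c6c(O[Si](C)(C)C(C)(C)C)cc(O[Si](C)(C)C(C)(C)C)cc6O[C@H](c6ccc(O[Si](C)(C)C(C)(C)C)c(O[Si](C)(C)C(C)(C)C)c6)[C@@H]5O[Si](C)(C)C(C)(C)C)c4O[C@H](c4ccc(O[Si](C)(C)C(C)(C)C)c(O[Si](C)(C)C(C)(C)C)c4)[C@H]3O[Si](C)(C)C(C)(C)C)c2O[C@@H]1c1ccc(O[Si](C)(C)C(C)(C)C)c(O[Si](C)(C)C(C)(C)C)c1 | intermediate
17 | T 3-O-[2-(N,N'-ditosylhydrazin-1-yl)acetate] of 15 | Cc1ccc(cc1)S(=O)(=O)NN(S(=O)(=O)c1ccc(C)cc1)CC(=O)O[C@H]1Cc2c(O[Si](C)(C)C(C)(C)C)cc(O[Si](C)(C)C(C)(C)C)c([C@@H]3c4c(O[Si](C)(C)C(C)(C)C)cc(O[Si](C)(C)C(C)(C)C)c([C@H]5c6c(O[Si](C)(C)C(C)(C)C)cc(O[Si](C)(C)C(C)(C)C)cc6O[C@H](c6ccc(O[Si](C)(C)C(C)(C)C)c(O[Si](C)(C)C(C)(C)C)c6)[C@@H]5O[Si](C)(C)C(C)(C)C)c4O[C@H](c4ccc(O[Si](C)(C)C(C)(C)C)c(O[Si](C)(C)C(C)(C)C)c4)[C@H]3O[Si](C)(C)C(C)(C)C)c2O[C@@H]1c1ccc(O[Si](C)(C)C(C)(C)C)c(O[Si](C)(C)C(C)(C)C)c1 | intermediate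
18 | T 3-O-(2-diazoacetate) of 15 | [N-]=[N+]=CC(=O)O[C@H]1Cc2c(O[Si](C)(C)C(C)(C)C)cc(O[Si](C)(C)C(C)(C)C)c([C@@H]3c4c(O[Si](C)(C)C(C)(C)C)cc(O[Si](C)(C)C(C)(C)C)c([C@H]5c6c(O[Si](C)(C)C(C)(C)C)cc(O[Si](C)(C)C(C)(C)C)cc6O[C@H](c6ccc(O[Si](C)(C)C(C)(C)C)c(O[Si](C)(C)C(C)(C)C)c6)[C@@H]5O[Si](C)(C)C(C)(C)C)c4O[C@H](c4ccc(O[Si](C)(C)C(C)(C)C)c(O[Si](C)(C)C(C)(C)C)c4)[C@H]3O[Si](C)(C)C(C)(C)C)c2O[C@@H]1c1ccc(O[Si](C)(C)C(C)(C)C)c(O[Si](C)(C)C(C)(C)C)c1 | intermediate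
19 | cyclopent-2-en-1-one | O=C1C=CCC1 | starting material
20 | lithiated diazoacetate of 18 (lithium on the diazo carbon) | [Li]C(=[N+]=[N-])C(=O)O[C@H]1Cc2c(O[Si](C)(C)C(C)(C)C)cc(O[Si](C)(C)C(C)(C)C)c([C@@H]3c4c(O[Si](C)(C)C(C)(C)C)cc(O[Si](C)(C)C(C)(C)C)c([C@H]5c6c(O[Si](C)(C)C(C)(C)C)cc(O[Si](C)(C)C(C)(C)C)cc6O[C@H](c6ccc(O[Si](C)(C)C(C)(C)C)c(O[Si](C)(C)C(C)(C)C)c6)[C@@H]5O[Si](C)(C)C(C)(C)C)c4O[C@H](c4ccc(O[Si](C)(C)C(C)(C)C)c(O[Si](C)(C)C(C)(C)C)c4)[C@H]3O[Si](C)(C)C(C)(C)C)c2O[C@@H]1c1ccc(O[Si](C)(C)C(C)(C)C)c(O[Si](C)(C)C(C)(C)C)c1 | intermediate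
21 | T 3-O-[2-diazo-2-((1R)-1-hydroxycyclopent-2-en-1-yl)acetate] of 15 | O[C@]1(C=CCC1)C(=[N+]=[N-])C(=O)O[C@H]1Cc2c(O[Si](C)(C)C(C)(C)C)cc(O[Si](C)(C)C(C)(C)C)c([C@@H]3c4c(O[Si](C)(C)C(C)(C)C)cc(O[Si](C)(C)C(C)(C)C)c([C@H]5c6c(O[Si](C)(C)C(C)(C)C)cc(O[Si](C)(C)C(C)(C)C)cc6O[C@H](c6ccc(O[Si](C)(C)C(C)(C)C)c(O[Si](C)(C)C(C)(C)C)c6)[C@@H]5O[Si](C)(C)C(C)(C)C)c4O[C@H](c4ccc(O[Si](C)(C)C(C)(C)C)c(O[Si](C)(C)C(C)(C)C)c4)[C@H]3O[Si](C)(C)C(C)(C)C)c2O[C@@H]1c1ccc(O[Si](C)(C)C(C)(C)C)c(O[Si](C)(C)C(C)(C)C)c1 | intermediate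
22 | T 3-O-[2-((1R)-1-hydroxycyclopent-2-en-1-yl)-2-oxoacetate] of 15 (key-step precursor) | O[C@]1(C=CCC1)C(=O)C(=O)O[C@H]1Cc2c(O[Si](C)(C)C(C)(C)C)cc(O[Si](C)(C)C(C)(C)C)c([C@@H]3c4c(O[Si](C)(C)C(C)(C)C)cc(O[Si](C)(C)C(C)(C)C)c([C@H]5c6c(O[Si](C)(C)C(C)(C)C)cc(O[Si](C)(C)C(C)(C)C)cc6O[C@H](c6ccc(O[Si](C)(C)C(C)(C)C)c(O[Si](C)(C)C(C)(C)C)c6)[C@@H]5O[Si](C)(C)C(C)(C)C)c4O[C@H](c4ccc(O[Si](C)(C)C(C)(C)C)c(O[Si](C)(C)C(C)(C)C)c4)[C@H]3O[Si](C)(C)C(C)(C)C)c2O[C@@H]1c1ccc(O[Si](C)(C)C(C)(C)C)c(O[Si](C)(C)C(C)(C)C)c1 | intermediate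
23 | T 3-O-[(1S)-1-hydroxy-6-oxocyclohex-2-ene-1-carboxylate] of 15 (key-step product) | O=C1CCC=C[C@@]1(O)C(=O)O[C@H]1Cc2c(O[Si](C)(C)C(C)(C)C)cc(O[Si](C)(C)C(C)(C)C)c([C@@H]3c4c(O[Si](C)(C)C(C)(C)C)cc(O[Si](C)(C)C(C)(C)C)c([C@H]5c6c(O[Si](C)(C)C(C)(C)C)cc(O[Si](C)(C)C(C)(C)C)cc6O[C@H](c6ccc(O[Si](C)(C)C(C)(C)C)c(O[Si](C)(C)C(C)(C)C)c6)[C@@H]5O[Si](C)(C)C(C)(C)C)c4O[C@H](c4ccc(O[Si](C)(C)C(C)(C)C)c(O[Si](C)(C)C(C)(C)C)c4)[C@H]3O[Si](C)(C)C(C)(C)C)c2O[C@@H]1c1ccc(O[Si](C)(C)C(C)(C)C)c(O[Si](C)(C)C(C)(C)C)c1 | intermediate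
24 | epicatechin-(4β→8)-catechin-(4α→8)-catechin 3-O-[(1S)-1-hydroxy-6-oxocyclohex-2-ene-1-carboxylate] on unit T (CNP0159807.2) | O=C1CCC=C[C@@]1(O)C(=O)O[C@H]1Cc2c(O)cc(O)c([C@@H]3c4c(O)cc(O)c([C@H]5c6c(O)cc(O)cc6O[C@H](c6ccc(O)c(O)c6)[C@@H]5O)c4O[C@H](c4ccc(O)c(O)c4)[C@H]3O)c2O[C@@H]1c1ccc(O)c(O)c1 | target

**Summary**

Total step count: 18.
Longest linear sequence: 15 steps (steps 1, 2, 3, then 7 to 18, from (+)-catechin).

**Steps most likely to fail**

Step 17 (key ring expansion). The ring CH2 may migrate in competition with the alkene carbon, the ester group may shift onward to give the conjugated enone isomer, or the chelate geometry may not be held, so that chirality transfer from the carbinol is incomplete. The fallback builds the acyl ring by known chemistry; it sets out from 15 and comes back at 23. Birch reduction of 2-methoxybenzoic acid (Na, liquid NH3, then NH4Cl) gives 2-methoxycyclohexa-2,5-diene-1-carboxylic acid F1. Esterification of 15 with F1 (DCC, DMAP, CH2Cl2, 0 °C) gives the dienyl ester F2. Hydrolysis of its enol ether (aqueous oxalic acid, THF, 0 °C) gives the 6-oxocyclohex-2-ene-1-carboxylate F3. α-Hydroxylation of this β-keto ester with NaN(SiMe3)2 and an enantiopure (camphorsulfonyl)oxaziridine at −78 °C, the reagent enantiomer being chosen for the (1S) product, gives 23 after chromatographic removal of the C1 epimer.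

Step 15 (diazo aldol). The addition has no facial bias, and the two carbinol epimers of a large lipophilic molecule may not separate; conjugate addition or retro-aldol on work-up would also cost material. The fallback moves the separation to a small molecule; it sets out from 15 and comes back at 22. Ethyl diazoacetate, LiN(iPr)2 and 19 (THF, −78 °C) give racemic ethyl 2-diazo-2-(1-hydroxycyclopent-2-en-1-yl)acetate F4. DMDO gives racemic ethyl 2-(1-hydroxycyclopent-2-en-1-yl)-2-oxoacetate F5. Preparative chromatography on a chiral stationary phase gives the (R)-enantiomer F6. LiOH (THF/H2O, 0 °C, brief) gives (R)-2-(1-hydroxycyclopent-2-en-1-yl)-2-oxoacetic acid F7. Esterification of 15 with F7 (DCC, catalytic DMAP, CH2Cl2, 0 °C; the tertiary hydroxyl does not compete) gives 22.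

Step 8 (second interflavan coupling). The cation from 8 may be captured by the free C8 of another molecule of 8 or of the new trimer, or by C6 of the dimer, so that oligomers and regioisomers form and the valuable dimer 9 must be used in excess. The fallback caps C8 of the electrophile; it sets out from 6 and comes back at 11. Bromination of 6 (NBS, CH2Cl2, −40 °C) gives 8-bromo-5,7,3',4'-tetra-O-benzylepicatechin F8. TBSOTf and 2,6-lutidine give its 3-O-TBS ether F9. DDQ and 2-ethoxyethanol give the capped 4β-(2-ethoxyethoxy) electrophile F10, which cannot self-condense. Equimolar coupling with 9 (TMSOTf, CH2Cl2, −78 °C) gives the 8-bromo trimer F11, whose upper unit can no longer act as a nucleophile. Hydrogenolysis (H2, Pd(OH)2/C, Et3N, THF/EtOAc) removes the bromine together with the twelve benzyl groups and gives 11.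

**Further compounds**

F1 | step 17 | 2-methoxycyclohexa-2,5-diene-1-carboxylic acid (racemic) | COC1=CCC=CC1C(=O)O
F2 | step 17 | T 3-O-(2-methoxycyclohexa-2,5-diene-1-carboxylate) of 15 (both C1 epimers) | COC1=CCC=CC1C(=O)O[C@H]1Cc2c(O[Si](C)(C)C(C)(C)C)cc(O[Si](C)(C)C(C)(C)C)c([C@@H]3c4c(O[Si](C)(C)C(C)(C)C)cc(O[Si](C)(C)C(C)(C)C)c([C@H]5c6c(O[Si](C)(C)C(C)(C)C)cc(O[Si](C)(C)C(C)(C)C)cc6O[C@H](c6ccc(O[Si](C)(C)C(C)(C)C)c(O[Si](C)(C)C(C)(C)C)c6)[C@@H]5O[Si](C)(C)C(C)(C)C)c4O[C@H](c4ccc(O[Si](C)(C)C(C)(C)C)c(O[Si](C)(C)C(C)(C)C)c4)[C@H]3O[Si](C)(C)C(C)(C)C)c2O[C@@H]1c1ccc(O[Si](C)(C)C(C)(C)C)c(O[Si](C)(C)C(C)(C)C)c1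
F3 | step 17 | T 3-O-(6-oxocyclohex-2-ene-1-carboxylate) of 15 (both C1 epimers) | O=C1CCC=CC1C(=O)O[C@H]1Cc2c(O[Si](C)(C)C(C)(C)C)cc(O[Si](C)(C)C(C)(C)C)c([C@@H]3c4c(O[Si](C)(C)C(C)(C)C)cc(O[Si](C)(C)C(C)(C)C)c([C@H]5c6c(O[Si](C)(C)C(C)(C)C)cc(O[Si](C)(C)C(C)(C)C)cc6O[C@H](c6ccc(O[Si](C)(C)C(C)(C)C)c(O[Si](C)(C)C(C)(C)C)c6)[C@@H]5O[Si](C)(C)C(C)(C)C)c4O[C@H](c4ccc(O[Si](C)(C)C(C)(C)C)c(O[Si](C)(C)C(C)(C)C)c4)[C@H]3O[Si](C)(C)C(C)(C)C)c2O[C@@H]1c1ccc(O[Si](C)(C)C(C)(C)C)c(O[Si](C)(C)C(C)(C)C)c1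
F4 | step 15 | ethyl 2-diazo-2-(1-hydroxycyclopent-2-en-1-yl)acetate (racemic) | CCOC(=O)C(=[N+]=[N-])C1(O)C=CCC1
F5 | step 15 | ethyl 2-(1-hydroxycyclopent-2-en-1-yl)-2-oxoacetate (racemic) | CCOC(=O)C(=O)C1(O)C=CCC1
F6 | step 15 | ethyl 2-[(1R)-1-hydroxycyclopent-2-en-1-yl]-2-oxoacetate | CCOC(=O)C(=O)[C@]1(O)C=CCC1
F7 | step 15 | 2-[(1R)-1-hydroxycyclopent-2-en-1-yl]-2-oxoacetic acid | OC(=O)C(=O)[C@]1(O)C=CCC1
F8 | step 8 | 8-bromo-5,7,3',4'-tetra-O-benzyl-(−)-epicatechin | O[C@@H]1Cc2c(OCc3ccccc3)cc(OCc3ccccc3)c(Br)c2O[C@@H]1c1ccc(OCc2ccccc2)c(OCc2ccccc2)c1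
F9 | step 8 | 8-bromo-5,7,3',4'-tetra-O-benzyl-3-O-TBS-(−)-epicatechin | CC(C)(C)[Si](C)(C)O[C@@H]1Cc2c(OCc3ccccc3)cc(OCc3ccccc3)c(Br)c2O[C@@H]1c1ccc(OCc2ccccc2)c(OCc2ccccc2)c1
F10 | step 8 | 8-bromo-5,7,3',4'-tetra-O-benzyl-3-O-TBS-4β-(2-ethoxyethoxy)-(−)-epicatechin | CCOCCO[C@H]1c2c(OCc3ccccc3)cc(OCc3ccccc3)c(Br)c2O[C@H](c2ccc(OCc3ccccc3)c(OCc3ccccc3)c2)[C@@H]1O[Si](C)(C)C(C)(C)C
F11 | step 8 | 8-bromo (unit U) derivative of trimer 10 | O[C@H]1Cc2c(OCc7ccccc7)cc(OCc7ccccc7)c([C@@H]3c4c(OCc7ccccc7)cc(OCc7ccccc7)c([C@H]5c6c(OCc7ccccc7)cc(OCc7ccccc7)c(Br)c6O[C@H](c6ccc(OCc7ccccc7)c(OCc7ccccc7)c6)[C@@H]5O[Si](C)(C)C(C)(C)C)c4O[C@H](c4ccc(OCc7ccccc7)c(OCc7ccccc7)c4)[C@H]3O[Si](C)(C)C(C)(C)C)c2O[C@@H]1c1ccc(OCc7ccccc7)c(OCc7ccccc7)c1
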